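**Plan**

- Retrosynthesis: the C3′–C4′ bond (alkenylzinc addition to a C3′ aldehyde) and the C4 methylene are cut first. Then C4–C5 and C6–C7 of the seven-membered ring are cut together (ethylene de Mayo reaction), then C7–C1′ (Michael addition to crotonaldehyde) and C7–C8 (Claisen). The remaining cyclopentene keto ester comes from (S)-carvone by Wolff ring contraction.
- Enabling feature: in the seven-membered ring, C4 (methylene carbon) and C8 (carbinol carbon) are latent ketones joined by C7 on one side and by the unsubstituted C5–C6 pair on the other. This 1,5-dicarbonyl can come from a five-membered C4–C7–C8 dione once ethylene is inserted between C4 and C7.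
- Forward order: cyclopentene ring A (ring contraction), five-membered dione ring B (Claisen), then the seven-membered ring by [2+2] photocycloaddition of ethylene to the C4 enol acetate and retro-aldol opening. The side chain is finished last.
- Stereochemistry: C3a from carvone; C8a by kinetic protonation anti to the isopropenyl group; C1 by epoxidation anti to the ring substituents; C1′ by the aminocatalyst; C7 by protonation of the ring-expanded enolate on the open face; C3′ by the chiral zinc catalyst; C8 by hydroxyl-directed hydride delivery.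

Key step: step 10

Remark: all intermediates carry the atom labels of the target (ring atoms C1–C8a, side chain C1′–C5′); β is the face of the ring-fusion hydrogens; ring A is the cyclopentene and ring B the five-membered dione ring that is later enlarged.

**Step 1**
Reactants: 1 (S)-carvone
Product: 3 6-diazocarvone, via 6-trifluoroacetylcarvone 2 (not isolated)
Conditions: LiN(SiMe3)2, THF, −78 °C; CF3CO2CH2CF3; aqueous HCl wash; then MsN3, Et3N, H2O, MeCN, rt
Reagents that add atoms: methanesulfonyl azide, CS(=O)(=O)N=[N+]=[N-]
Why: Detrifluoroacetylative (Regitz-type) diazo transfer, in which the kinetic cross-conjugated enolate is acylated at C6 and the resulting 1,3-dicarbonyl passes its activated position to the azide with loss of the trifluoroacetyl group, so the diazo group enters only at the α′ carbon and C5 is untouched.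

**Step 2**
Reactants: 3 6-diazocarvone
Product: 5 methyl (1S,5S)-2-methyl-5-(prop-1-en-2-yl)cyclopent-2-ene-1-carboxylate, via vinylketene 4 (not isolated)
Conditions: hν (Hg lamp, Pyrex, >300 nm), MeOH, 0 °C
Reagents that add atoms: methanol, CO
Why: Photochemical Wolff rearrangement of a cyclic α-diazo ketone, in which the vinyl carbon migrates to give the ring-contracted vinylketene, methanol adds, and kinetic protonation of the ester dienol at its α-carbon from the face away from the isopropenyl group should give the cis ester with the ring double bond left out of conjugation.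

**Step 3**
Reactants: 5 methyl (1S,5S)-2-methyl-5-(prop-1-en-2-yl)cyclopent-2-ene-1-carboxylate
Product: 6 epoxy ester (oxygen on the face opposite CO2Me and isopropenyl)
Conditions: 3-chloroperoxybenzoic acid (mCPBA, 1.05 equiv), NaHCO3, CH2Cl2, −20 → 0 °C
Reagents that add atoms: mCPBA, OOC(=O)c1cccc(Cl)c1
Why: Prilezhaev epoxidation, in which the trisubstituted ring alkene is more electron-rich than the 1,1-disubstituted isopropenyl group and the peracid should approach anti to the two cis substituents, placing the oxygen that becomes the C1 hydroxyl on the β face.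

**Step 4**
Reactants: 6 epoxy ester
Product: 8 epoxy keto ester, via ozonide 7 (not isolated)
Conditions: O3, CH2Cl2, −78 °C; PPh3, −78 °C → rt
Reagents that add atoms: ozone, [O-][O+]=O
Why: Ozonolysis with reductive work-up cleaves the only remaining alkene to the methyl ketone that will supply C4 and C7, while epoxide and ester are inert and no stereocentre is formed.

**Step 5**
Reactants: 8 epoxy keto ester
Product: 11 methyl (1S,2S,5S)-2-acetyl-5-hydroxy-5-methylcyclopent-3-ene-1-carboxylate, via hydroxy selenide 9 (not isolated), via selenoxide 10 (not isolated)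
Conditions: NaSePh [from (PhSe)2 and NaBH4 until gas evolution ends], MeOH/THF, 0 °C → rt; then 30% H2O2, 0 °C → rt
Reagents that add atoms: none
Why: Epoxide-to-allylic-alcohol transposition by selenide opening and selenoxide syn-elimination, in which the selenolate attacks the secondary C2 with inversion and the selenoxide can only eliminate towards C3 because C1 is quaternary, so the C1–O bond from step 3 is kept and C2=C3 appears.

**Step 6**
Reactants: 11 methyl (1S,2S,5S)-2-acetyl-5-hydroxy-5-methylcyclopent-3-ene-1-carboxylate
Product: 12 methyl (1S,2S,5S)-2-acetyl-5-methyl-5-(triethylsilyloxy)cyclopent-3-ene-1-carboxylate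
Conditions: Et3SiOTf, 2,6-lutidine, CH2Cl2, −78 °C
Reagents that add atoms: triethylsilyl trifluoromethanesulfonate, CC[Si](CC)(CC)OS(=O)(=O)C(F)(F)F
Why: Silylation of a tertiary alcohol with a silyl triflate and a hindered pyridine base, run at −78 °C so that the methyl ketone is not converted into its silyl enol ether.

**Step 7**
Reactants: 12 methyl (1S,2S,5S)-2-acetyl-5-methyl-5-(triethylsilyloxy)cyclopent-3-ene-1-carboxylate
Product: 13 (1S,5S,8S)-8-methyl-8-(triethylsilyloxy)bicyclo[3.3.0]oct-6-ene-2,4-dione
Conditions: LiN(SiMe3)2 (2.2 equiv), THF, −78 → 0 °C; aqueous NH4Cl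
Reagents that add atoms: none
Why: Intramolecular Claisen (Dieckmann-type) condensation, in which the hindered amide base removes a methyl proton of the ketone faster than the C3a or C8a protons, the enolate closes ring B on the cis ester (5-exo-trig), and the second equivalent of base stores the product as its dione enolate, the cis fusion being the only one the bicyclo[3.3.0] frame allows.

**Step 8**
Reactants: 13 (1S,5S,8S)-8-methyl-8-(triethylsilyloxy)bicyclo[3.3.0]oct-6-ene-2,4-dione; 14 (E)-crotonaldehyde
Product: 16 hydroxy dione (C7 carries the (2R)-4-hydroxybutan-2-yl group), via Michael aldehyde 15 (not isolated)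
Conditions: 14 (1.5 equiv), (S)-α,α-diphenylprolinol trimethylsilyl ether (10 mol%), CH2Cl2, 0 °C; then MeOH, NaBH4, −20 °C
Reagents that add atoms: none
Why: Iminium-catalysed Michael addition of a cyclic 1,3-dione to an enal with in-flask borohydride reduction, in which the diphenyl(silyloxy)methyl group of the (S)-catalyst shields one face of the (E)-iminium ion so that C7 adds to the β-carbon from the open face to give (R)-C1′ under catalyst control, and the aldehyde is reduced while the dione is protected as its enolate.

**Step 9**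
Reactants: 16 hydroxy dione
Product: 17 C4 enol acetate with acetylated side chain
Conditions: Ac2O (3 equiv), Et3N, 4-(dimethylamino)pyridine (10 mol%), CH2Cl2, 0 °C → rt
Reagents that add atoms: acetic anhydride, CC(=O)OC(C)=O
Why: Acetylation of the primary alcohol and O-acylation of the 2-alkyl-1,3-dione, in which the C4 oxygen, flanked only by C3a–H, is less hindered than the C8 oxygen next to the quaternary C1 with its methyl and silyloxy groups, and 4-(dimethylamino)pyridine-mediated acyl exchange should let the less congested C4 enol acetate accumulate.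

**Step 10**
Reactants: 17 C4 enol acetate with acetylated side chain; 18 ethylene
Product: 21 (1S,3aS,7R,8aS)-7-[(2R)-4-hydroxybutan-2-yl]-1-methyl-1-(triethylsilyloxy)-1,3a,5,6,7,8a-hexahydroazulene-4,8-dione, via cyclobutane photoadduct 19 (not isolated), via cyclobutanol 20 (not isolated)
Conditions: hν (350 nm, Pyrex), ethylene-saturated CH2Cl2, −78 °C; then K2CO3 (0.3 equiv), MeOH, 0 °C
Reagents that add atoms: none
Why: Excitation of the acyloxy enone near 350 nm and intersystem crossing give its triplet, which adds ethylene stepwise through a 1,4-biradical, and closure of that biradical on the convex face forms C4–C5 and C6–C7 in the only ring closure of the step, a cyclobutane made by radical recombination (formal [2+2] photocycloaddition). Carbonate in methanol then removes both acetates, and the C4 alkoxide of cyclobutanol 20, lying β to the C8 ketone, undergoes retro-aldol cleavage of the C4–C7 bond under release of four-ring strain, so that the seven-membered ring arises by two-carbon enlargement of ring B and not by a further cyclisation; the closest known reaction type is the de Mayo reaction of cyclic 1,3-dione enol acetates with alkenes. The only new stereocentre that survives is C7, set when the C7–C8 enolate is protonated by methanol from the open β face, which places the side chain cis to the C8a–C1 bond across the ketone, the arrangement also expected to be the more stable; the quaternary C4 centre of 19 is destroyed. Regiochemistry rests solely on the acetyl group sitting on the C4 oxygen (step 9), because ethylene is symmetric and the retro-aldol can only break the bond between the carbinol carbon and the carbon α to the remaining ketone. Chemoselectivity over the ring A alkene is expected because C2=C3 does not absorb at 350 nm, lies above the enone triplet in energy, and could add to it only by building a bicyclo[2.1.0]pentane. Low temperature, a little carbonate and a short contact time are chosen so that C3a, which becomes allylic and α to the new C4 ketone, keeps its configuration.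

**Step 11**
Reactants: 21 hydroazulene-4,8-dione
Product: 22 (1S,3aS,7R,8aS)-7-[(2R)-4-hydroxybutan-2-yl]-1-methyl-4-methylidene-1-(triethylsilyloxy)-3a,4,5,6,7,8a-hexahydroazulen-8(1H)-one
Conditions: Zn, CH2Br2, TiCl4, THF, 0 °C (pre-formed reagent); then 21, CH2Cl2, 0 °C → rt
Reagents that add atoms: dibromomethane, BrCBr
Why: Takai–Lombardo methylenation, in which the non-basic zinc–titanium methylene reagent olefinates the C4 ketone, which has a CH2 neighbour, in preference to the C8 ketone held between two tertiary carbons, and does not enolise C3a.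

**Step 12**
Reactants: 22 methylene ketone with free primary alcohol
Product: 23 (3R)-3-[(1S,3aS,7R,8aS)-1-methyl-4-methylidene-8-oxo-1-(triethylsilyloxy)-1,3a,4,5,6,7,8,8a-octahydroazulen-7-yl]butanal
Conditions: Dess–Martin periodinane, NaHCO3, CH2Cl2, 0 °C → rt
Reagents that add atoms: none
Why: Dess–Martin oxidation of the primary alcohol to the aldehyde under buffered conditions that leave the silyl ether, the ketone and the alkenes alone.

**Step 13**
Reactants: 23 side-chain aldehyde; 24 1-bromo-2-methylprop-1-ene
Product: 25 (3′R)-allylic alcohol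
Conditions: 24, t-BuLi (2 equiv), Et2O, −78 °C; ZnBr2 (0.5 equiv), −78 → 0 °C; N,N,N′,N′-tetraethylethylenediamine; (2S)-(−)-3-exo-morpholinoisoborneol (10 mol%), toluene; then 23, 0 °C; aqueous NH4Cl
Reagents that add atoms: none
Why: Amino-alcohol-catalysed enantioselective addition of an alkenylzinc reagent to an aldehyde, in which the zinc alkoxide of the isoborneol ligand is expected to deliver the alkenyl group to the Si face and so give (R)-C3′ under catalyst control (the nearest stereocentre is two atoms away), the diamine keeps LiBr from promoting a racemic background reaction, and the hindered ketone does not react with organozinc species.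

**Step 14**
Reactants: 25 (3′R)-allylic alcohol
Product: 26 (3′R)-allylic acetate
Conditions: Ac2O, pyridine, 4-(dimethylamino)pyridine (5 mol%), CH2Cl2, 0 °C
Reagents that add atoms: acetic anhydride, CC(=O)OC(C)=O
Why: Standard acylation of a secondary allylic alcohol, the only free hydroxyl present.

**Step 15**
Reactants: 26 (3′R)-allylic acetate
Product: 27 C1 hydroxy C8 ketone
Conditions: Bu4NF, AcOH (1:1), THF, 0 °C → rt
Reagents that add atoms: none
Why: Fluoride cleavage of the silyl ether, buffered with acetic acid so that the acetate is not cleaved and the β-hydroxy ketone does not undergo retro-aldol opening.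

**Step 16**
Reactants: 27 C1 hydroxy C8 ketone
Product: 28 target, (2R,4R)-2-[(1S,3aS,7R,8S,8aR)-1,8-dihydroxy-1-methyl-4-methylidene-1,3a,4,5,6,7,8,8a-octahydroazulen-7-yl]-6-methylhept-5-en-4-yl acetate
Conditions: Me4N[BH(OAc)3], MeCN/AcOH, −20 °C
Reagents that add atoms: none
Why: Hydroxyl-directed (Evans–Saksena) reduction, in which the C1 hydroxyl exchanges onto boron and delivers hydride through a six-membered transition state to the β face of the C8 carbonyl, also the open face because ring A and the C7 side chain cover the α face, which should give the (8S) alcohol while the acetate is inert to the reagent.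

**Compound list**

1 | (S)-(+)-carvone, (5S)-2-methyl-5-(prop-1-en-2-yl)cyclohex-2-en-1-one | O=C1C[C@@H](C(C)=C)CC=C1C | starting material
2 | 6-trifluoroacetylcarvone, (5S)-2-methyl-5-(prop-1-en-2-yl)-6-(trifluoroacetyl)cyclohex-2-en-1-one (C6 epimers and enol) | O=C1C(C(=O)C(F)(F)F)[C@@H](C(C)=C)CC=C1C | intermediate (not isolated)
3 | 6-diazocarvone, (5R)-6-diazo-2-methyl-5-(prop-1-en-2-yl)cyclohex-2-en-1-one (C5 spatially as in 1; descriptor changes by priority) | O=C1C(=[N+]=[N-])[C@@H](C(C)=C)CC=C1C | intermediate
4 | vinylketene, [2-methyl-5-(prop-1-en-2-yl)cyclopent-2-en-1-ylidene]methanone (C5 as in 1) | O=C=C1[C@@H](C(C)=C)CC=C1C | intermediate (not isolated)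
5 | methyl (1S,5S)-2-methyl-5-(prop-1-en-2-yl)cyclopent-2-ene-1-carboxylate (ester and isopropenyl cis) | COC(=O)[C@H]1[C@@H](C(C)=C)CC=C1C | intermediate
6 | methyl 1-methyl-3-(prop-1-en-2-yl)-6-oxabicyclo[3.1.0]hexane-2-carboxylate, epoxide oxygen trans to the cis ester and isopropenyl groups | COC(=O)[C@H]1[C@@H](C(C)=C)C[C@H]2[C@]1(C)O2 | intermediate
7 | ozonide of 6 (3-methyl-1,2,4-trioxolan-3-yl in place of isopropenyl) | COC(=O)[C@H]1[C@@H](C3(C)OOCO3)C[C@H]2[C@]1(C)O2 | intermediate (not isolated)
8 | methyl 3-acetyl-1-methyl-6-oxabicyclo[3.1.0]hexane-2-carboxylate (stereochemistry as in 6) | COC(=O)[C@H]1[C@@H](C(C)=O)C[C@H]2[C@]1(C)O2 | intermediate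
9 | hydroxy selenide, methyl 5-acetyl-2-hydroxy-2-methyl-3-(phenylselanyl)cyclopentane-1-carboxylate, OH trans to SePh and to the ester | COC(=O)[C@H]1[C@@H](C(C)=O)C[C@@H]([Se]c2ccccc2)[C@]1(C)O | intermediate (not isolated)
10 | selenoxide of 9 | COC(=O)[C@H]1[C@@H](C(C)=O)C[C@@H]([Se](=O)c2ccccc2)[C@]1(C)O | intermediate (not isolated)
11 | methyl (1S,2S,5S)-2-acetyl-5-hydroxy-5-methylcyclopent-3-ene-1-carboxylate | COC(=O)[C@H]1[C@@H](C(C)=O)C=C[C@]1(C)O | intermediate
12 | methyl (1S,2S,5S)-2-acetyl-5-methyl-5-(triethylsilyloxy)cyclopent-3-ene-1-carboxylate | COC(=O)[C@H]1[C@@H](C(C)=O)C=C[C@]1(C)O[Si](CC)(CC)CC | intermediate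
13 | (1S,5S,8S)-8-methyl-8-(triethylsilyloxy)-cis-bicyclo[3.3.0]oct-6-ene-2,4-dione | O=C1CC(=O)[C@H]2[C@@H]1C=C[C@]2(C)O[Si](CC)(CC)CC | intermediate
14 | (E)-crotonaldehyde | C/C=C/C=O | starting material
15 | Michael aldehyde, (3R)-3-[(1S,5S,8S)-8-methyl-2,4-dioxo-8-(triethylsilyloxy)bicyclo[3.3.0]oct-6-en-3-yl]butanal | O=C1C([C@H](C)CC=O)C(=O)[C@H]2[C@@H]1C=C[C@]2(C)O[Si](CC)(CC)CC | intermediate (not isolated)
16 | (1S,5S,8S)-3-[(2R)-4-hydroxybutan-2-yl]-8-methyl-8-(triethylsilyloxy)bicyclo[3.3.0]oct-6-ene-2,4-dione | O=C1C([C@H](C)CCO)C(=O)[C@H]2[C@@H]1C=C[C@]2(C)O[Si](CC)(CC)CC | intermediate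
17 | (3R)-3-[(1S,5S,8S)-4-acetoxy-8-methyl-2-oxo-8-(triethylsilyloxy)bicyclo[3.3.0]octa-3,6-dien-3-yl]butyl acetate (enol acetate on the target C4 oxygen) | CC(=O)OC1=C([C@H](C)CCOC(C)=O)C(=O)[C@H]2[C@@H]1C=C[C@]2(C)O[Si](CC)(CC)CC | intermediate
18 | ethylene | C=C | starting material
19 | cyclobutane photoadduct of 17 (cyclobutane cis-fused across C4–C7 on the β face, tertiary acetate at C4) | CC(=O)O[C@@]13CC[C@@]3([C@H](C)CCOC(C)=O)C(=O)[C@H]2[C@@H]1C=C[C@]2(C)O[Si](CC)(CC)CC | intermediate (not isolated)
20 | cyclobutanol from 19 (both acetates removed) | O[C@@]13CC[C@@]3([C@H](C)CCO)C(=O)[C@H]2[C@@H]1C=C[C@]2(C)O[Si](CC)(CC)CC | intermediate (not isolated)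
21 | (1S,3aS,7R,8aS)-7-[(2R)-4-hydroxybutan-2-yl]-1-methyl-1-(triethylsilyloxy)-1,3a,5,6,7,8a-hexahydroazulene-4,8-dione | O=C1CC[C@H]([C@H](C)CCO)C(=O)[C@H]2[C@@H]1C=C[C@]2(C)O[Si](CC)(CC)CC | intermediate
22 | (1S,3aS,7R,8aS)-7-[(2R)-4-hydroxybutan-2-yl]-1-methyl-4-methylidene-1-(triethylsilyloxy)-3a,4,5,6,7,8a-hexahydroazulen-8(1H)-one | C=C1CC[C@H]([C@H](C)CCO)C(=O)[C@H]2[C@@H]1C=C[C@]2(C)O[Si](CC)(CC)CC | intermediate
23 | (3R)-3-[(1S,3aS,7R,8aS)-1-methyl-4-methylidene-8-oxo-1-(triethylsilyloxy)-1,3a,4,5,6,7,8,8a-octahydroazulen-7-yl]butanal | C=C1CC[C@H]([C@H](C)CC=O)C(=O)[C@H]2[C@@H]1C=C[C@]2(C)O[Si](CC)(CC)CC | intermediate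
24 | 1-bromo-2-methylprop-1-ene | CC(C)=CBr | starting material
25 | (1S,3aS,7R,8aS)-7-[(2R,4R)-4-hydroxy-6-methylhept-5-en-2-yl]-1-methyl-4-methylidene-1-(triethylsilyloxy)-3a,4,5,6,7,8a-hexahydroazulen-8(1H)-one | C=C1CC[C@H]([C@H](C)C[C@H](C=C(C)C)O)C(=O)[C@H]2[C@@H]1C=C[C@]2(C)O[Si](CC)(CC)CC | intermediate
26 | (2R,4R)-6-methyl-2-[(1S,3aS,7R,8aS)-1-methyl-4-methylidene-8-oxo-1-(triethylsilyloxy)-1,3a,4,5,6,7,8,8a-octahydroazulen-7-yl]hept-5-en-4-yl acetate | C=C1CC[C@H]([C@H](C)C[C@H](C=C(C)C)OC(C)=O)C(=O)[C@H]2[C@@H]1C=C[C@]2(C)O[Si](CC)(CC)CC | intermediate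
27 | (2R,4R)-2-[(1S,3aS,7R,8aS)-1-hydroxy-1-methyl-4-methylidene-8-oxo-1,3a,4,5,6,7,8,8a-octahydroazulen-7-yl]-6-methylhept-5-en-4-yl acetate | C=C1CC[C@H]([C@H](C)C[C@H](C=C(C)C)OC(C)=O)C(=O)[C@H]2[C@@H]1C=C[C@]2(C)O | intermediate
28 | (2R,4R)-2-[(1S,3aS,7R,8S,8aR)-1,8-dihydroxy-1-methyl-4-methylidene-1,3a,4,5,6,7,8,8a-octahydroazulen-7-yl]-6-methylhept-5-en-4-yl acetate | C=C1CC[C@H]([C@H](C)C[C@H](C=C(C)C)OC(C)=O)[C@H](O)[C@H]2[C@@H]1C=C[C@]2(C)O | target

**Step count and risks**

Total: 16 steps. Longest linear sequence: 16 steps, from (S)-carvone 1 to 28; compounds 14, 18 and 24 are commercial building blocks.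

Steps most likely to fail:

1. Step 10. The ring-expanded C7–C8 enolate may be protonated from both faces, and base contact long enough to correct this would also risk epimerisation at C3a or migration of C2=C3 into conjugation with the C4 ketone. Fallback, from 17, returning at 22: irradiation and methanolysis are run as in step 10 and stopped as soon as the acetates are gone. The 7-epi-dione F1 that accompanies 21 is not separated but carried through the Takai–Lombardo methylenation of step 11, giving the 7-epi methylene ketone F2 beside 22. In these methylene ketones C3a is no longer next to a carbonyl, so the mixture can be equilibrated at C7 alone with 1,8-diazabicyclo[5.4.0]undec-7-ene in toluene at rt. The 2,7-cis ketone 22 is the expected thermodynamic product.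

2. Step 9. Acetylation may occur in part on the C8 oxygen, and that regioisomer would insert the two carbons between C7 and C8 in the photostep. Fallback, from 16, returning at 21: 2,2,2-trichloro-1,1-dimethylethyl chloroformate and pyridine in CH2Cl2 at 0 °C convert both hydroxyl functions into the bis(carbonate) F3. The tertiary alkoxycarbonyl group is much bulkier than acetyl and should go to the C4 oxygen only. Irradiation with ethylene as in step 10, without the carbonate treatment, gives the cyclobutane bis(carbonate) F4. Zn in THF/AcOH at rt then removes both carbonates by reductive fragmentation, which frees cyclobutanol 20 without base and lets it open to 21.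

3. Step 13. Halogen–metal exchange or transmetalation may be incomplete and facial control in the alkenyl transfer weak, giving C3′ epimers that lie far from the other stereocentres and are hard to separate. Fallback, from 23, returning at 25: 2-methylprop-1-enylmagnesium bromide (from 24 and Mg in THF) is added at −78 °C to give the C3′-epimeric allylic alcohols F5. MnO2 in CH2Cl2 oxidises only the allylic alcohol to the enone F6. CBS reduction with (S)-1-methyl-3,3-diphenyltetrahydro-1H,3H-pyrrolo[1,2-c][1,3,2]oxazaborole (10 mol%) and catecholborane in toluene at −78 °C, in which the alkenyl group acts as the large substituent, should return the (3′R) alcohol 25 and leave the hindered C8 ketone alone.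

**Further compounds**

F1 | step 10 | (1S,3aS,7S,8aS)-7-[(2R)-4-hydroxybutan-2-yl]-1-methyl-1-(triethylsilyloxy)-1,3a,5,6,7,8a-hexahydroazulene-4,8-dione (C7 epimer of 21) | O=C1CC[C@@H]([C@H](C)CCO)C(=O)[C@H]2[C@@H]1C=C[C@]2(C)O[Si](CC)(CC)CC
F2 | step 10 | (1S,3aS,7S,8aS)-7-[(2R)-4-hydroxybutan-2-yl]-1-methyl-4-methylidene-1-(triethylsilyloxy)-3a,4,5,6,7,8a-hexahydroazulen-8(1H)-one (C7 epimer of 22) | C=C1CC[C@@H]([C@H](C)CCO)C(=O)[C@H]2[C@@H]1C=C[C@]2(C)O[Si](CC)(CC)CC
F3 | step 9 | bis(2,2,2-trichloro-1,1-dimethylethyl carbonate) of 16 (enol carbonate on the C4 oxygen, alkyl carbonate on the side-chain oxygen) | CC(C)(OC(=O)OC1=C([C@H](C)CCOC(=O)OC(C)(C)C(Cl)(Cl)Cl)C(=O)[C@H]2[C@@H]1C=C[C@]2(C)O[Si](CC)(CC)CC)C(Cl)(Cl)Cl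
F4 | step 9 | ethylene photoadduct of F3 (cyclobutane across C4–C7, tertiary carbonate at C4) | CC(C)(OC(=O)O[C@@]13CC[C@@]3([C@H](C)CCOC(=O)OC(C)(C)C(Cl)(Cl)Cl)C(=O)[C@H]2[C@@H]1C=C[C@]2(C)O[Si](CC)(CC)CC)C(Cl)(Cl)Cl
F5 | step 13 | C3′-epimeric mixture of allylic alcohol 25 | C=C1CC[C@H]([C@H](C)CC(C=C(C)C)O)C(=O)[C@H]2[C@@H]1C=C[C@]2(C)O[Si](CC)(CC)CC
F6 | step 13 | (1S,3aS,7R,8aS)-1-methyl-7-[(2R)-6-methyl-4-oxohept-5-en-2-yl]-4-methylidene-1-(triethylsilyloxy)-3a,4,5,6,7,8a-hexahydroazulen-8(1H)-one | C=C1CC[C@H]([C@H](C)CC(=O)C=C(C)C)C(=O)[C@H]2[C@@H]1C=C[C@]2(C)O[Si](CC)(CC)CC
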